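I decided to follow the slope of target as a share of the charge per minute, and not a single yield at 25 min.

common to all: gas 48 mM (held)
- delta: starting material 0.039 M; temperature 86 °C; run made earlier
- zeta: starting material 0.058 M; temperature 100 °C; run made earlier
- red: starting material 0.078 M; temperature 105 °C; time 25 min
- green: starting material 0.078 M; temperature 80 °C; time 25 min
- grey: starting material 0.078 M; at 80 °C until 20 min, from then on at 105 °C; time 25 min

- delta (time / min: target / %): 10.0: 3.2; 20.0: 9.2; 30.0: 14.8; 40.0: 21.7; 50.0: 28.3; 60.0: 34.3
- zeta (time / min: target / %): 2.00: 0.5; 3.00: 0.5; 6.00: 1.8; 10.0: 5.3; 15.0: 9.8; 25.0: 18.1

(readings scatter by 0.5 percentage points)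

1. the flask that comes out highest in amount of target, in percent of the starting material charged, or "all alike" when all lie within 1.5 percentage points (red / green / grey / all alike)
2. target at the end, in percent of the starting material charged, red
3. target at the end, in percent of the starting material charged, green
4. target at the end, in percent of the starting material charged, grey

- at the start none of the gas is in solution
- a reading or a percentage of target counts all its forms, free or not

Both runs rise in a straight line after a delay. I read each slope from the late readings and each delay from where the line meets zero:

delta: 0.00650 /min, delay 7.23 min

zeta: 0.00830 /min, delay 3.19 min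

The two slopes give an apparent activation energy, and from it I reckoned the slope at each flask's temperature:

19.5 kJ/mol

at 105 °C: 0.00902 /min

at 80 °C: 0.00582 /min

I carried forward the working slope of red, the share of its charge turning to target per minute on the straight part, a pseudo-first-order constant. I gave red the delay of zeta and gave green the delay of delta:

red: 19.7%

green: 10.3%

grey: 11.9%

The weak link was the scaling with charge, since the two runs differ in charge as well as temperature. When I redid grey in mM/min, with no scaling by charge, it fell to 6.94%. I kept the share reckoning and noted that lower figure as the low side of my estimate.

The forecast judged that “the reaction looks zero order in starting material”. It gave red 18%, green 4.6% and grey 7.6%, with red highest, and its grey lay below mine.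

Red gave 18.8%, green 7.80% and grey 13.4%, so red came out highest, and grey stood 5.8 percentage points above the forecast.

    2 starting material → homo dimer (k = 0.0150 /M/min, Ea = 65.0 kJ/mol)
    crystals ⇌ target, rate k2*(cs2 - [target]) while solid is left; crystals form when [target] > cs2 (solubility = 1.00 mM, k = 0.150 /min)
    gas ⇌ reagent, rate k3*(csat - [reagent]) (kL = 0.0270 /min)
    starting material + reagent → target (k = 0.320 /M/min, Ea = 67.0 kJ/mol)
    2 reagent → side product (k = 0.350 /M/min, Ea = 67.0 kJ/mol)
    (constants at 80 °C)

Grey stood above my 11.9%. From 5.52% at 20.0 min, grey rose at 0.0157 /min up to 25 min, faster than the working slope of red. For red read at 60.0 min, the working slope gives 51.2%. That flask held 43.5% target, 25.0% homo dimer and 31.4% starting material.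

The data were computed from invented constants; the scatter is artificial.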